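The route rests on cutting C8–C9 and the C1–O(acyl) bond: C9 and C1 are the β- and α-carbons of the enol ether on O2 in the pyran ring, and C8 with its exocyclic C10 can derive from an alkyne. In one gold-catalysed operation, C9 of a 4H-pyran attacks a tethered alkyne (5-exo-dig, closing the cyclopentane C5–C6–C7–C8–C9) and isovaleric acid caps C1, which sets C9 and C1 and leaves the C8=C10 methylene for dihydroxylation. The precursor is a (4S)-4H-pyran-3-carbaldehyde carrying a (2S)-2-silyloxybut-3-ynyl chain at C5; its formyl group silences the second enol ether and later becomes C11.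

Key step: step 7

Remark: iridoid numbering (C1, O2, C3–C11) is used for all ring compounds. The target is (1S,4aS,6S,7R,7aS): O7 and C10 are β, O8 is α, so the C8 hydroxyl must enter anti to the C7 ester.

Remark: the propargylic oxygen is carried as a TBS ether. A silyl ether does not divert the gold step into acyloxy or hydride shifts, and TBS (unlike TES) should survive the Vilsmeier and acid-catalysed steps before it.

Assumption: the sense of induction of the two chiral reagents (Si-face allylation by the (+)-α-pinene-derived borane in step 1; the 4S cycloadduct from the (1S,2R)-aminoindanol-derived chromium catalyst in step 4) is taken over from simple aldehydes; should either prove opposite on these substrates, its enantiomer is used.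

Step 1
Reactants: 1 3-(trimethylsilyl)prop-2-ynal; 2 allylmagnesium bromide
Product: 4 (3S)-1-(trimethylsilyl)hex-5-en-1-yn-3-ol, via borinate ester 3 (not isolated)
Conditions: (−)-Ipc2BOMe [from (+)-α-pinene], 2, Et2O, −78 °C to rt; then 1, −78 °C; ethanolamine work-up
Reagents that add atoms: none
Why: Brown asymmetric allylboration runs through a closed chair transition state in which the isopinocampheyl groups steer the allyl group to the Si face of the ynal, which should give the S carbinol that becomes C7.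

Step 2
Reactants: 4 (3S)-1-(trimethylsilyl)hex-5-en-1-yn-3-ol
Product: 5 (3S)-3-(tert-butyldimethylsilyloxy)-1-(trimethylsilyl)hex-5-en-1-yne
Conditions: TBSCl, imidazole, DMF, 0 °C to rt
Reagents that add atoms: tert-butyldimethylsilyl chloride, CC(C)(C)[Si](C)(C)Cl
Why: Imidazole-promoted silyl ether formation on a secondary propargylic alcohol is routine and leaves the stereocentre untouched.

Step 3
Reactants: 5 (3S)-3-(tert-butyldimethylsilyloxy)-1-(trimethylsilyl)hex-5-en-1-yne; 6 (E)-crotonaldehyde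
Product: 7 (2E,5S)-5-(tert-butyldimethylsilyloxy)-7-(trimethylsilyl)hept-2-en-6-ynal
Conditions: 6 (5 equiv), second-generation Hoveyda–Grubbs catalyst RuCl2(H2IMes)(=CH-C6H4-2-OiPr) (3 mol %), CH2Cl2, 40 °C
Reagents that add atoms: none
Why: Olefin cross-metathesis of the terminal alkene with excess crotonaldehyde should give the E-enal directly, the bulky C-silylated alkyne being inert to the ruthenium carbene.

Step 4
Reactants: 7 (2E,5S)-5-(tert-butyldimethylsilyloxy)-7-(trimethylsilyl)hept-2-en-6-ynal; 8 ethyl vinyl ether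
Product: 10 (2S,4S)-2-ethoxy-4-[(2S)-2-(tert-butyldimethylsilyloxy)but-3-yn-1-yl]-3,4-dihydro-2H-pyran, via silylalkyne cycloadduct 9 (not isolated)
Conditions: 8 (10 equiv), CrCl(L) (5 mol %; L = dianion of the Schiff base from (1S,2R)-1-aminoindan-2-ol and 3-(1-adamantyl)-2-hydroxy-5-methylbenzaldehyde), 4 Å MS, rt; then evaporate, K2CO3 (0.2 equiv), MeOH, 0 °C to rt
Reagents that add atoms: none
Why: The inverse-electron-demand hetero-Diels–Alder reaction of the enal (as 1-oxadiene) with the vinyl ether under the chiral tridentate Schiff-base chromium chloride catalyst (trivalent chromium) is catalyst-controlled, should override the remote silyloxy centre and set the ring carbon that becomes C5 (endo mode, ethoxy cis), and base-catalysed methanolysis of the C–Si bond then frees the alkyne without touching acetal, enol ether or TBS ether.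

Step 5
Reactants: 10 (2S,4S)-2-ethoxy-4-[(2S)-2-(tert-butyldimethylsilyloxy)but-3-yn-1-yl]-3,4-dihydro-2H-pyran
Product: 12 (2S,4S)-2-ethoxy-4-[(2S)-2-(tert-butyldimethylsilyloxy)but-3-yn-1-yl]-3,4-dihydro-2H-pyran-5-carbaldehyde, via iminium chloride 11 (not isolated)
Conditions: (chloromethylene)dimethyliminium chloride (1.2 equiv), DMF/CH2Cl2, 0 °C; then aq. NaOAc, 0 °C to rt
Reagents that add atoms: (chloromethylene)dimethyliminium chloride, C[N+](C)=CCl.[Cl-]; water, O
Why: Vilsmeier–Haack formylation attacks the β-carbon of the cyclic enol ether, the only nucleophilic carbon present (terminal alkyne and secondary TBS ether do not react), and hydrolysis of the iminium salt should give the vinylogous formate that carries C11 with the C5 centre untouched.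

Step 6
Reactants: 12 (2S,4S)-2-ethoxy-4-[(2S)-2-(tert-butyldimethylsilyloxy)but-3-yn-1-yl]-3,4-dihydro-2H-pyran-5-carbaldehyde
Product: 13 (4S)-4-[(2S)-2-(tert-butyldimethylsilyloxy)but-3-yn-1-yl]-4H-pyran-3-carbaldehyde
Conditions: PPTS (10 mol %), toluene, 90 °C, 5 Å MS
Reagents that add atoms: none
Why: Acid-catalysed elimination of ethanol from the cyclic acetal (acetal to enol ether conversion, as used to make 4H-pyrans from 2-alkoxy-3,4-dihydro-2H-pyrans) is driven by trapping ethanol on the sieves, and the product should tolerate the conditions because its ring oxygen is part of a vinylogous ester.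

Step 7
Reactants: 13 (4S)-4-[(2S)-2-(tert-butyldimethylsilyloxy)but-3-yn-1-yl]-4H-pyran-3-carbaldehyde; 14 isovaleric acid
Product: 15 (1S,4aS,6S,7aS)-6-(tert-butyldimethylsilyloxy)-4-formyl-7-methylidene-1,4a,5,6,7,7a-hexahydrocyclopenta[c]pyran-1-yl 3-methylbutanoate
Conditions: [(2-biphenylyl)tBu2P]Au(NCMe)SbF6 (5 mol %), 14 (3 equiv), 4 Å MS, CH2Cl2, −20 °C to rt
Reagents that add atoms: none
Why: Proposed new method: the cationic phosphine gold complex (monovalent gold) π-activates the terminal alkyne so that C8 becomes electrophilic, the enol-ether β-carbon C9 attacks it anti to gold, and the resulting C1 oxocarbenium ion (or its cyclopropyl gold carbene form) is captured by isovaleric acid before protodeauration of the C10 vinylgold species releases the C8=C10 methylene and the catalyst. The closest known reactions are the gold-catalysed alkoxy- and hydroxycyclisations of 1,6-enynes and the 5-exo-dig carbocyclisations of enol ethers and silyl enol ethers onto alkynes; capture by a carboxylic acid on a 4H-pyran has not been shown. The cyclopentane (C5–C6–C7–C8–C9) closes in the 5-exo-dig mode, favoured over 6-endo because the alkyne is terminal and C8 is its internal, cation-stabilising carbon. C9 is set by the three-atom tether from C5, which can reach only the face of the pyran that carries C6 and so gives the cis ring fusion; C1 is set by anti addition across C1=C9, the carboxylate entering opposite the new C9–C8 bond into the axial, anomerically preferred position to give the 1β ester. The step needs C9 to react and not C4, the other enol-ether carbon equally distant from C8; the formyl group makes C3=C4 a push–pull system and C4 fully substituted, so only C9 is nucleophilic, and it also lowers the basicity of the ring oxygen so that isovaleric acid alone should neither protonate the enol ether nor ionise the product acylal.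

Step 8
Reactants: 15 (1S,4aS,6S,7aS)-6-(tert-butyldimethylsilyloxy)-4-formyl-7-methylidene-1,4a,5,6,7,7a-hexahydrocyclopenta[c]pyran-1-yl 3-methylbutanoate
Product: 16 (1S,4aS,6S,7aS)-4-formyl-6-hydroxy-7-methylidene-1,4a,5,6,7,7a-hexahydrocyclopenta[c]pyran-1-yl 3-methylbutanoate
Conditions: HF·pyridine, pyridine, THF, 0 °C to rt
Reagents that add atoms: none
Why: Buffered fluoride cleavage of the secondary silyl ether should spare the C1 acylal, which is stabilised against ionisation by the electron-poor ring oxygen of the vinylogous formate.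

Step 9
Reactants: 17 (E)-4-hydroxycinnamic acid (p-coumaric acid)
Product: 19 (E)-3-[4-(tert-butyldimethylsilyloxy)phenyl]prop-2-enoic acid, via bis-silyl coumarate 18 (not isolated)
Conditions: TBSCl (2.2 equiv), imidazole, DMF, rt; then AcOH/THF/H2O, rt
Reagents that add atoms: tert-butyldimethylsilyl chloride, CC(C)(C)[Si](C)(C)Cl
Why: Exhaustive silylation followed by selective hydrolysis of the far more labile silyl ester is the standard phenol protection of a hydroxycinnamic acid and leaves the aryl TBS ether, which is stable to mild acid.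

Step 10
Reactants: 16 (1S,4aS,6S,7aS)-4-formyl-6-hydroxy-7-methylidene-1,4a,5,6,7,7a-hexahydrocyclopenta[c]pyran-1-yl 3-methylbutanoate; 19 (E)-3-[4-(tert-butyldimethylsilyloxy)phenyl]prop-2-enoic acid
Product: 20 (1S,4aS,6S,7aS)-4-formyl-7-methylidene-1-(3-methylbutanoyloxy)-1,4a,5,6,7,7a-hexahydrocyclopenta[c]pyran-6-yl (E)-3-[4-(tert-butyldimethylsilyloxy)phenyl]prop-2-enoate
Conditions: EDC·HCl, DMAP, CH2Cl2, 0 °C to rt
Reagents that add atoms: none
Why: Steglich esterification acylates the only hydroxyl group with retention at C7, acyl transfer from the acylpyridinium ion being much faster than any attack of DMAP on the acylal.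

Step 11
Reactants: 20 (1S,4aS,6S,7aS)-4-formyl-7-methylidene-1-(3-methylbutanoyloxy)-1,4a,5,6,7,7a-hexahydrocyclopenta[c]pyran-6-yl (E)-3-[4-(tert-butyldimethylsilyloxy)phenyl]prop-2-enoate
Product: 21 (1S,4aS,6S,7R,7aS)-4-formyl-7-hydroxy-7-(hydroxymethyl)-1-(3-methylbutanoyloxy)-1,4a,5,6,7,7a-hexahydrocyclopenta[c]pyran-6-yl (E)-3-[4-(tert-butyldimethylsilyloxy)phenyl]prop-2-enoate
Conditions: OsO4 (5 mol %), NMO (1.5 equiv), acetone/H2O, 0 °C to rt, stopped at full conversion of 20
Reagents that add atoms: osmium tetroxide, O=[Os](=O)(=O)=O; N-methylmorpholine N-oxide, C[N+]1([O-])CCOCC1; water, O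
Why: Upjohn dihydroxylation should pick the 1,1-disubstituted C8=C10 alkene, which is more electron-rich than the conjugated cinnamate and the push–pull C3=C4 bond, and OsO4 should approach anti to the allylic C7 ester (Kishi-type control on a cyclic allylic ester), placing the C8 hydroxyl α and C10 β.

Step 12
Reactants: 21 (1S,4aS,6S,7R,7aS)-4-formyl-7-hydroxy-7-(hydroxymethyl)-1-(3-methylbutanoyloxy)-1,4a,5,6,7,7a-hexahydrocyclopenta[c]pyran-6-yl (E)-3-[4-(tert-butyldimethylsilyloxy)phenyl]prop-2-enoate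
Product: 22 (1S,4aS,6S,7R,7aS)-7-hydroxy-4,7-bis(hydroxymethyl)-1-(3-methylbutanoyloxy)-1,4a,5,6,7,7a-hexahydrocyclopenta[c]pyran-6-yl (E)-3-[4-(tert-butyldimethylsilyloxy)phenyl]prop-2-enoate
Conditions: NaBH4, CeCl3·7H2O, MeOH/THF, −78 °C; pH 7 buffer work-up
Reagents that add atoms: none
Why: Luche reduction delivers hydride 1,2 to the C11 aldehyde of the vinylogous formate at low temperature and should leave the two esters, the acylal and the enol ether untouched.

Step 13
Reactants: 22 (1S,4aS,6S,7R,7aS)-7-hydroxy-4,7-bis(hydroxymethyl)-1-(3-methylbutanoyloxy)-1,4a,5,6,7,7a-hexahydrocyclopenta[c]pyran-6-yl (E)-3-[4-(tert-butyldimethylsilyloxy)phenyl]prop-2-enoate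
Product: 23 luzonoid A, (1S,4aS,6S,7R,7aS)-7-hydroxy-4,7-bis(hydroxymethyl)-1-(3-methylbutanoyloxy)-1,4a,5,6,7,7a-hexahydrocyclopenta[c]pyran-6-yl (E)-3-(4-hydroxyphenyl)prop-2-enoate
Conditions: TBAF (1.1 equiv), AcOH (1.5 equiv), THF, 0 °C
Reagents that add atoms: none
Why: Buffered fluoride desilylation cleaves the aryl silyl ether within minutes at 0 °C (phenoxide is a good leaving group from silicon), which should spare the acid-sensitive acylal and enol ether and avoid base-induced migration of the C7 ester to O10.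

Compound list
1 | 3-(trimethylsilyl)prop-2-ynal | C[Si](C)(C)C#CC=O | starting material
2 | allylmagnesium bromide | C=CC[Mg]Br | starting material
3 | (3S)-1-(trimethylsilyl)hex-5-en-1-yn-3-yl diisopinocampheylborinate (isopinocampheyl groups from (+)-α-pinene) | C=CC[C@H](OB([C@@H]1C[C@@H]2C[C@H]([C@H]1C)C2(C)C)[C@@H]1C[C@@H]2C[C@H]([C@H]1C)C2(C)C)C#C[Si](C)(C)C | intermediate
4 | (3S)-1-(trimethylsilyl)hex-5-en-1-yn-3-ol | C=CC[C@H](O)C#C[Si](C)(C)C | intermediate
5 | (3S)-3-(tert-butyldimethylsilyloxy)-1-(trimethylsilyl)hex-5-en-1-yne | C=CC[C@H](O[Si](C)(C)C(C)(C)C)C#C[Si](C)(C)C | intermediate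
6 | (E)-crotonaldehyde | C/C=C/C=O | starting material
7 | (2E,5S)-5-(tert-butyldimethylsilyloxy)-7-(trimethylsilyl)hept-2-en-6-ynal | O=C/C=C/C[C@H](O[Si](C)(C)C(C)(C)C)C#C[Si](C)(C)C | intermediate
8 | ethyl vinyl ether | C=COCC | starting material
9 | (2S,4S)-2-ethoxy-4-[(2S)-2-(tert-butyldimethylsilyloxy)-4-(trimethylsilyl)but-3-yn-1-yl]-3,4-dihydro-2H-pyran | CCO[C@@H]1C[C@H](C[C@H](O[Si](C)(C)C(C)(C)C)C#C[Si](C)(C)C)C=CO1 | intermediate
10 | (2S,4S)-2-ethoxy-4-[(2S)-2-(tert-butyldimethylsilyloxy)but-3-yn-1-yl]-3,4-dihydro-2H-pyran | CCO[C@@H]1C[C@H](C[C@H](O[Si](C)(C)C(C)(C)C)C#C)C=CO1 | intermediate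
11 | N-{[(2S,4S)-2-ethoxy-4-[(2S)-2-(tert-butyldimethylsilyloxy)but-3-yn-1-yl]-3,4-dihydro-2H-pyran-5-yl]methylidene}-N-methylmethanaminium chloride | CCO[C@@H]1C[C@H](C[C@H](O[Si](C)(C)C(C)(C)C)C#C)C(C=[N+](C)C)=CO1.[Cl-] | intermediate
12 | (2S,4S)-2-ethoxy-4-[(2S)-2-(tert-butyldimethylsilyloxy)but-3-yn-1-yl]-3,4-dihydro-2H-pyran-5-carbaldehyde | CCO[C@@H]1C[C@H](C[C@H](O[Si](C)(C)C(C)(C)C)C#C)C(C=O)=CO1 | intermediate
13 | (4S)-4-[(2S)-2-(tert-butyldimethylsilyloxy)but-3-yn-1-yl]-4H-pyran-3-carbaldehyde | O=CC1=COC=C[C@@H]1C[C@H](O[Si](C)(C)C(C)(C)C)C#C | intermediate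
14 | isovaleric acid (3-methylbutanoic acid) | CC(C)CC(=O)O | starting material
15 | (1S,4aS,6S,7aS)-6-(tert-butyldimethylsilyloxy)-4-formyl-7-methylidene-1,4a,5,6,7,7a-hexahydrocyclopenta[c]pyran-1-yl 3-methylbutanoate | CC(C)CC(=O)O[C@@H]1OC=C(C=O)[C@H]2C[C@H](O[Si](C)(C)C(C)(C)C)C(=C)[C@@H]12 | intermediate
16 | (1S,4aS,6S,7aS)-4-formyl-6-hydroxy-7-methylidene-1,4a,5,6,7,7a-hexahydrocyclopenta[c]pyran-1-yl 3-methylbutanoate | CC(C)CC(=O)O[C@@H]1OC=C(C=O)[C@H]2C[C@H](O)C(=C)[C@@H]12 | intermediate
17 | (E)-4-hydroxycinnamic acid (p-coumaric acid) | O=C(O)/C=C/c1ccc(O)cc1 | starting material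
18 | tert-butyldimethylsilyl (E)-3-[4-(tert-butyldimethylsilyloxy)phenyl]prop-2-enoate | CC(C)(C)[Si](C)(C)OC(=O)/C=C/c1ccc(O[Si](C)(C)C(C)(C)C)cc1 | intermediate
19 | (E)-3-[4-(tert-butyldimethylsilyloxy)phenyl]prop-2-enoic acid | O=C(O)/C=C/c1ccc(O[Si](C)(C)C(C)(C)C)cc1 | intermediate
20 | (1S,4aS,6S,7aS)-4-formyl-7-methylidene-1-(3-methylbutanoyloxy)-1,4a,5,6,7,7a-hexahydrocyclopenta[c]pyran-6-yl (E)-3-[4-(tert-butyldimethylsilyloxy)phenyl]prop-2-enoate | CC(C)CC(=O)O[C@@H]1OC=C(C=O)[C@H]2C[C@H](OC(=O)/C=C/c3ccc(O[Si](C)(C)C(C)(C)C)cc3)C(=C)[C@@H]12 | intermediate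
21 | (1S,4aS,6S,7R,7aS)-4-formyl-7-hydroxy-7-(hydroxymethyl)-1-(3-methylbutanoyloxy)-1,4a,5,6,7,7a-hexahydrocyclopenta[c]pyran-6-yl (E)-3-[4-(tert-butyldimethylsilyloxy)phenyl]prop-2-enoate | CC(C)CC(=O)O[C@@H]1OC=C(C=O)[C@H]2C[C@H](OC(=O)/C=C/c3ccc(O[Si](C)(C)C(C)(C)C)cc3)[C@](O)(CO)[C@@H]12 | intermediate
22 | (1S,4aS,6S,7R,7aS)-7-hydroxy-4,7-bis(hydroxymethyl)-1-(3-methylbutanoyloxy)-1,4a,5,6,7,7a-hexahydrocyclopenta[c]pyran-6-yl (E)-3-[4-(tert-butyldimethylsilyloxy)phenyl]prop-2-enoate | CC(C)CC(=O)O[C@@H]1OC=C(CO)[C@H]2C[C@H](OC(=O)/C=C/c3ccc(O[Si](C)(C)C(C)(C)C)cc3)[C@](O)(CO)[C@@H]12 | intermediate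
23 | luzonoid A | CC(C)CC(=O)O[C@@H]1OC=C(CO)[C@H]2C[C@H](OC(=O)/C=C/c3ccc(O)cc3)[C@](O)(CO)[C@@H]12 | target

Total step count: 13. Longest linear sequence: 12 steps (steps 1–8 and 10–13, from 3-(trimethylsilyl)prop-2-ynal); step 9 is a one-step side branch.

Steps most likely to fail

Step 7. The enol ether C1=C9 is made electron-poor by the vinylogous formate and may attack the gold-bound alkyne too slowly. Intermolecular addition of the acid to the alkyne, skeletal rearrangement of the enyne or unselective capture at C1 could then take over. The fallback uses known radical chemistry and sets out from 13. NIS in wet acetonitrile at 0 °C should convert the only nucleophilic alkene into the trans-iodohydrin (4R)-6-hydroxy-5-iodo-4-[(2S)-2-(tert-butyldimethylsilyloxy)but-3-yn-1-yl]-5,6-dihydro-4H-pyran-3-carbaldehyde F1. Slow addition of Bu3SnH with Et3B/air in toluene generates the C9 radical, which closes the cyclopentane by 5-exo-dig attack on the alkyne and, after hydrogen transfer to the vinyl radical, should give the cis-fused lactol (4aS,6S,7aS)-6-(tert-butyldimethylsilyloxy)-1-hydroxy-7-methylidene-1,4a,5,6,7,7a-hexahydrocyclopenta[c]pyran-4-carbaldehyde F2. Isovaleric anhydride with DMAP and Et3N in CH2Cl2 at 0 °C then acylates the equilibrating lactol, which should favour the axial 1β ester trans to the C9–C8 bond. The route is rejoined at 15.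

Step 6. Ionisation may occur at the endocyclic C1–O2 bond instead of the exocyclic C–OEt bond, because the vinylogous carboxylate is the better leaving group. That would give ring-opened enol ethers or oligomers; hydride loss from C5 on heating is a further risk. The fallback sets out from 12. Hydrolysis of the acetal with AcOH/THF/H2O at rt should give the lactol (4S)-2-hydroxy-4-[(2S)-2-(tert-butyldimethylsilyloxy)but-3-yn-1-yl]-3,4-dihydro-2H-pyran-5-carbaldehyde F3. Sulfonylation of the anomeric hydroxyl and base-induced elimination (MsCl, Et3N, CH2Cl2, −20 °C to rt) then make the exocyclic group the better leaving group and need neither acid nor heat. The route is rejoined at 13.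

Step 11. Osmylation of the cinnamate double bond may compete, or facial selectivity may be poor because the α face of C8=C10 is flanked by C1. The fallback changes the order so that the alkene is oxidised before the cinnamate is present and under the bulkier silyl ether; it sets out from 15.
- OsO4/NMO in acetone/H2O should give (1S,4aS,6S,7R,7aS)-6-(tert-butyldimethylsilyloxy)-4-formyl-7-hydroxy-7-(hydroxymethyl)-1,4a,5,6,7,7a-hexahydrocyclopenta[c]pyran-1-yl 3-methylbutanoate F4.
- HF·pyridine removes the C7 silyl group to give the triol (1S,4aS,6S,7R,7aS)-4-formyl-6,7-dihydroxy-7-(hydroxymethyl)-1,4a,5,6,7,7a-hexahydrocyclopenta[c]pyran-1-yl 3-methylbutanoate F5.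
- TESCl/imidazole at −20 °C should silylate only the primary C10 hydroxyl, giving the 10-O-triethylsilyl ether of that triol F6.
- Steglich esterification with 19 acylates the secondary C7 hydroxyl (the tertiary C8 hydroxyl does not react) to give the 7-O-[4-(tert-butyldimethylsilyloxy)cinnamoyl]-10-O-triethylsilyl aldehyde F7.
- Luche reduction gives the corresponding C11 alcohol F8.
- TBAF/AcOH in THF removes both silyl groups, so the route is rejoined at 23.

Further compounds
F1 | step 7 | (4R)-6-hydroxy-5-iodo-4-[(2S)-2-(tert-butyldimethylsilyloxy)but-3-yn-1-yl]-5,6-dihydro-4H-pyran-3-carbaldehyde (iodine trans to the side chain, hydroxyl trans to iodine) | O=CC1=CO[C@H](O)[C@@H](I)[C@@H]1C[C@H](O[Si](C)(C)C(C)(C)C)C#C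
F2 | step 7 | (4aS,6S,7aS)-6-(tert-butyldimethylsilyloxy)-1-hydroxy-7-methylidene-1,4a,5,6,7,7a-hexahydrocyclopenta[c]pyran-4-carbaldehyde (1β anomer drawn, equilibrating) | O[C@@H]1OC=C(C=O)[C@H]2C[C@H](O[Si](C)(C)C(C)(C)C)C(=C)[C@@H]12
F3 | step 6 | (4S)-2-hydroxy-4-[(2S)-2-(tert-butyldimethylsilyloxy)but-3-yn-1-yl]-3,4-dihydro-2H-pyran-5-carbaldehyde (anomeric mixture) | OC1C[C@H](C[C@H](O[Si](C)(C)C(C)(C)C)C#C)C(C=O)=CO1
F4 | step 11 | (1S,4aS,6S,7R,7aS)-6-(tert-butyldimethylsilyloxy)-4-formyl-7-hydroxy-7-(hydroxymethyl)-1,4a,5,6,7,7a-hexahydrocyclopenta[c]pyran-1-yl 3-methylbutanoate | CC(C)CC(=O)O[C@@H]1OC=C(C=O)[C@H]2C[C@H](O[Si](C)(C)C(C)(C)C)[C@](O)(CO)[C@@H]12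
F5 | step 11 | (1S,4aS,6S,7R,7aS)-4-formyl-6,7-dihydroxy-7-(hydroxymethyl)-1,4a,5,6,7,7a-hexahydrocyclopenta[c]pyran-1-yl 3-methylbutanoate | CC(C)CC(=O)O[C@@H]1OC=C(C=O)[C@H]2C[C@H](O)[C@](O)(CO)[C@@H]12
F6 | step 11 | 10-O-triethylsilyl ether of F5 | CC(C)CC(=O)O[C@@H]1OC=C(C=O)[C@H]2C[C@H](O)[C@](O)(CO[Si](CC)(CC)CC)[C@@H]12
F7 | step 11 | 7-O-[(E)-4-(tert-butyldimethylsilyloxy)cinnamoyl]-10-O-triethylsilyl aldehyde | CC(C)CC(=O)O[C@@H]1OC=C(C=O)[C@H]2C[C@H](OC(=O)/C=C/c3ccc(O[Si](C)(C)C(C)(C)C)cc3)[C@](O)(CO[Si](CC)(CC)CC)[C@@H]12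
F8 | step 11 | 7-O-[(E)-4-(tert-butyldimethylsilyloxy)cinnamoyl]-10-O-triethylsilyl C11 alcohol | CC(C)CC(=O)O[C@@H]1OC=C(CO)[C@H]2C[C@H](OC(=O)/C=C/c3ccc(O[Si](C)(C)C(C)(C)C)cc3)[C@](O)(CO[Si](CC)(CC)CC)[C@@H]12
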